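- Time is the setting I watch: the flask stands isothermal and is read at 50 min.

all flasks: substrate 0.050 M

| flask | coupling partner | remark | time |
|---|---|---|---|
| Tuesday's | 0.091 M | run made earlier |  |
| Wednesday's | 0.14 M | run made earlier |  |
| flask | 0.0650 M |  | 50 min |

- Tuesday's (time / min: target / %, intermediate A / %, intermediate B / %): 3.00: 0.1, 5.0, 0; 10.0: 1.9, 14.3, 0.4; 20.0: 4.2, 20.6, 2.7; 25.0: 5.9, 22.8, 4.5; 40.0: 8.3, 27.8, 8.0; 50.0: 10.1, 30.2, 9.5
- Wednesday's (time / min: target / %, intermediate A / %, intermediate B / %): 4.00: 0.1, 10.4, 0.8; 6.00: 0.8, 13.7, 1.0; 12.0: 3.7, 21.0, 2.7; 20.0: 6.3, 26.4, 6.8; 30.0: 8.4, 29.3, 10.8; 50.0: 10.9, 30.5, 19.9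

(scatter of a reading: 0.3 percentage points)

- steps under discussion: substrate + coupling partner -> intermediate A; coupling partner + intermediate A <-> intermediate B; substrate + coupling partner -> intermediate C; intermediate A <-> target; intermediate C -> intermediate A

* target present at 50 min, in percent of the substrate charged
* intermediate A present at 50 min, in percent of the substrate charged
* intermediate B present at 50 min, in percent of the substrate charged

- I work with what is left. The unseen fraction L is one minus target, intermediate A and intermediate B, each as a fraction of the substrate charged. Tuesday's run reads 66.8 % at 25.0 min, and Wednesday's run reads 60.5 % at 20.0 min.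
- I count coupling partner in equivalents of substrate, spending one per unit of seen product and taking the mean of start and end. That gives 1.65 for Tuesday's run and 2.60 for Wednesday's run.
- Dividing −ln L by mean partner and time gives 0.00976 min⁻¹ and 0.00965 min⁻¹. I carry their mean, the decay constant of the unseen fraction per equivalent of partner, 0.00971 min⁻¹.
- First the decay of L by itself: with the flask's 1.30 equivalents held at charge, a pseudo-first-order decay, I reckon L at 53.2 %.
- Then I draw partner down in the flask: my mean falls to 1.07, so my L for the flask comes out at 59.6 %. A second pass, with mean 1.10, gives 58.7 %.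
- Then the split: I scale Tuesday's share of intermediate B at 50.0 min by the ratio of mean partners, which gives 5.51 %. Tuesday's target over intermediate A, 0.334, divides the remainder into 8.96 % target and 26.8 % intermediate A.
- The forecast, holding that “substrate loss is first order in partner”, gives 8.1 % target, 25.2 % intermediate A and 5.2 % intermediate B, so it leaves 61.5 % unseen, more than my L.
- The flask gives 8.39 % target, 26.5 % intermediate A and 5.72 % intermediate B, each inside the forecast's range.

    substrate + coupling partner → intermediate A (k = 0.00380 M⁻¹ s⁻¹)
    coupling partner + intermediate A ⇌ intermediate B (K = 470 M⁻¹, k = 0.00270 M⁻¹ s⁻¹)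
    substrate + coupling partner → intermediate C (k = 0.00290 M⁻¹ s⁻¹)
    intermediate A ⇌ target (K = 0.370, k = 5.00 × 10⁻⁴ s⁻¹)
    intermediate C → intermediate A (k = 1.70 × 10⁻⁴ s⁻¹)

- The flask's L is 59.4 %, made of substrate 40.5 % and intermediate C 18.9 %. On the neighbouring flask, charged with 0.16 M of coupling partner and read at 50 min, 3.20 equivalents and the same passes give L = 25.3 %. That neighbouring flask shows 36.3 %, higher than my reckoning, and its L holds substrate 8.66 % and intermediate C 27.6 %.

(Readings and results are calculated on assumed constants; noise was put on by code.)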